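The ten-membered carbocycle carries its C3 ketone between two Z alkenes, C1=C2 and C4(Me)=C5, so the cross-conjugated dienone is treated as one molecule of carbon monoxide held by the alkenyl carbons C2 and C4, and both bonds to C3 are disconnected. A single palladium-catalysed carbonylative Stille macrocyclisation forms C2–C3 and C3–C4, closes the ten-membered ring and completes the (1Z,4Z)-dienone. Its precursor is a cis-disubstituted α-methylene-γ-butyrolactone (O, C12, C11, C7, C6): the C6 arm ends in a Z 1-methylalkenylstannane (C4), the C7 arm carries the silylated C8 and C10 oxygens and ends in a Z alkenyl iodide (C2). Fragments 1 and 2 are joined at C6–C7 by a chromium allylation.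

Key step: step 14

Numbering: C1–C10 are the ring carbons (C3 ketone, C6 lactone oxygen, C7 ring fusion, C8 ester, C10 carbinol); C11, C12 and C13 are the α-carbon, carbonyl and methylene of the lactone. TBS = tert-butyldimethylsilyl, TES = triethylsilyl. The CIP letters at C6 and C7 change with tin and silicon substituents although the spatial arrangement stays that of the target.
Assumption 1: the ProPhenol antipode in step 6 is defined by the carbinol it must give (4R in 8); its facial sense for this aldehyde is to be confirmed by Mosher analysis.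
Assumption 2: the target is taken as the open 10-hydroxy-3-ketone as drawn; 21 and 24 may equilibrate with their 3,10-hemiketal tautomers, which needs no separate step.

Step 1
Reactants: 1 (2E)-3-methylpent-2-en-4-yn-1-ol
Product: 2 [(2S,3S)-3-ethynyl-3-methyloxiran-2-yl]methanol
Conditions: Ti(OiPr)4 (cat.), L-(+)-diethyl tartrate (cat.), t-BuOOH, 4 Å sieves, CH2Cl2, −20 °C
Reagents that add atoms: tert-butyl hydroperoxide, CC(C)(C)OO
Why: Sharpless asymmetric epoxidation of a trisubstituted E allylic alcohol is reliable, the L-(+)-tartrate delivering oxygen to the face that gives the (2S,3S) epoxide and so fixing the future C10 centre, while the ethynyl group is inert to the titanium peroxide.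

Step 2
Reactants: 2 [(2S,3S)-3-ethynyl-3-methyloxiran-2-yl]methanol
Product: 3 (3R)-3-methylpent-4-yne-1,3-diol
Conditions: NaAlH2(OCH2CH2OCH3)2, THF, 0 °C
Reagents that add atoms: none
Why: In this hydroxyl-directed reductive opening of a 2,3-epoxy alcohol the aluminate bound at O1 delivers hydride to C2 (the future C9), so the 1,3-diol forms and the C–O bond of the tertiary centre is never broken.

Step 3
Reactants: 3 (3R)-3-methylpent-4-yne-1,3-diol
Product: 4 (3R,4Z)-5-iodo-3-methylpent-4-ene-1,3-diol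
Conditions: NaAlH2(OCH2CH2OCH3)2, THF, 0 °C to rt; EtOAc; I2, THF, −78 to 0 °C
Reagents that add atoms: iodine, II
Why: Alkoxide-directed trans-hydroalumination of the propargylic alcohol places aluminium on the terminal carbon cis to the carbinol carbon, and iodinolysis of the carbon–aluminium bond with retention gives the Z iodoalkene (hydroalumination–iodination).

Step 4
Reactants: 4 (3R,4Z)-5-iodo-3-methylpent-4-ene-1,3-diol
Product: 5 (1Z,3R)-1-iodo-3-methyl-3,5-bis(TESO)pent-1-ene
Conditions: Et3SiOTf, 2,6-lutidine, CH2Cl2, −78 to 0 °C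
Reagents that add atoms: triethylsilyl trifluoromethanesulfonate, CC[Si](CC)(CC)OS(=O)(=O)C(F)(F)F
Why: A silyl triflate with a hindered pyridine base silylates both the primary and the tertiary allylic hydroxyl at low temperature without ionising the tertiary centre (silyl ether formation).

Step 5
Reactants: 5 (1Z,3R)-1-iodo-3-methyl-3,5-bis(TESO)pent-1-ene
Product: 6 (3R,4Z)-5-iodo-3-methyl-3-(TESO)pent-4-enal
Conditions: (COCl)2, DMSO, CH2Cl2, −78 to −30 °C; Et3N, −78 °C to rt
Reagents that add atoms: none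
Why: Under Swern conditions the chlorosulfonium reagent cleaves the unhindered primary triethylsilyl ether and oxidises it in the same flask, whereas the tertiary silyl ether is too hindered to react (Swern oxidation of a primary silyl ether).

Step 6
Reactants: 6 (3R,4Z)-5-iodo-3-methyl-3-(TESO)pent-4-enal; 7 methyl propiolate
Product: 8 methyl (4R,6R,7Z)-4-hydroxy-8-iodo-6-methyl-6-(TESO)oct-7-en-2-ynoate
Conditions: Me2Zn, ProPhenol ligand (antipode giving the 4R carbinol, 20 mol %), Ph3PO (40 mol %), toluene, 4 °C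
Reagents that add atoms: none
Why: In this catalytic asymmetric alkynylation the dinuclear zinc–ProPhenol complex holds the aldehyde and the zinc propiolate side by side and delivers the alkynyl group to one carbonyl face, which sets the future C8 centre as R under catalyst control because the remote quaternary centre exerts little bias.

Step 7
Reactants: 8 methyl (4R,6R,7Z)-4-hydroxy-8-iodo-6-methyl-6-(TESO)oct-7-en-2-ynoate
Product: 9 methyl (4R,6R,7Z)-4-(TBSO)-8-iodo-6-methyl-6-(TESO)oct-7-en-2-ynoate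
Conditions: t-BuMe2SiOTf, 2,6-lutidine, CH2Cl2, −78 °C
Reagents that add atoms: tert-butyldimethylsilyl trifluoromethanesulfonate, CC(C)(C)[Si](C)(C)OS(=O)(=O)C(F)(F)F
Why: Silylation with the triflate and a hindered base at low temperature protects the propargylic hydroxyl before the base-sensitive γ-hydroxy ynoate can isomerise (silyl ether formation).

Step 8
Reactants: 9 methyl (4R,6R,7Z)-4-(TBSO)-8-iodo-6-methyl-6-(TESO)oct-7-en-2-ynoate
Product: 10 methyl (2Z,4R,6R,7Z)-4-(TBSO)-2-(hydroxymethyl)-8-iodo-6-methyl-6-(TESO)octa-2,7-dienoate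
Conditions: i-Bu2AlH, HMPA, THF, 0 °C; then monomeric CH2O (from cracked paraformaldehyde), THF, 0 °C to rt
Reagents that add atoms: formaldehyde, C=O
Why: The i-Bu2AlH–HMPA complex adds hydride to the β-carbon of the ynoate in a syn sense and spares the ester carbonyl, and the aluminium-bearing α-carbon then adds to formaldehyde with retention, so the hydroxymethyl group (C13) ends trans to C4 (conjugate hydroalumination with aldehyde trapping).

Step 9
Reactants: 10 methyl (2Z,4R,6R,7Z)-4-(TBSO)-2-(hydroxymethyl)-8-iodo-6-methyl-6-(TESO)octa-2,7-dienoate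
Product: 12 methyl (2Z,4R,6R,7Z)-2-(bromomethyl)-4-(TBSO)-8-iodo-6-methyl-6-(TESO)octa-2,7-dienoate, via E-bromide 11 (not isolated)
Conditions: CBr4, PPh3, CH2Cl2, 0 °C; then LiBr, THF, rt
Reagents that add atoms: carbon tetrabromide, BrC(Br)(Br)Br; lithium bromide, [Li+].[Br-]
Why: Appel bromination gives bromide 11 with the alkene geometry unchanged, and bromide ion then equilibrates it by reversible SN2′ addition–elimination to the more stable isomer 12 with the C4 substituent trans to the ester, any residual 11 being harmless because the allylchromium of step 13 does not remember this geometry.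

Step 10
Reactants: 13 ethyl but-2-ynoate
Product: 14 ethyl (2Z)-3-(tributylstannyl)but-2-enoate
Conditions: Bu3SnH, LiN(i-Pr)2, THF, 0 °C; PhSCu, −20 °C; 13, −48 °C, 4 h; MeOH
Reagents that add atoms: tributyltin hydride, CCCC[SnH](CCCC)CCCC
Why: In this stannylcupration of an ynoate the syn adduct equilibrates through its allenoate form at −48 °C in the absence of a proton source, so that protonation gives the isomer with tin cis to the ester.

Step 11
Reactants: 14 ethyl (2Z)-3-(tributylstannyl)but-2-enoate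
Product: 15 (2Z)-3-(tributylstannyl)but-2-en-1-ol
Conditions: i-Bu2AlH, CH2Cl2, −78 °C
Reagents that add atoms: none
Why: Hydride reduction of the enoate at low temperature gives the allylic alcohol by 1,2-addition and leaves the carbon–tin bond and the alkene geometry untouched.

Step 12
Reactants: 15 (2Z)-3-(tributylstannyl)but-2-en-1-ol
Product: 16 (2Z)-3-(tributylstannyl)but-2-enal
Conditions: MnO2, CH2Cl2, rt
Reagents that add atoms: none
Why: Allylic oxidation on the surface of MnO2 is neutral and mild, so the Z enal forms without isomerisation or loss of tin.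

Step 13
Reactants: 12 methyl (2Z,4R,6R,7Z)-2-(bromomethyl)-4-(TBSO)-8-iodo-6-methyl-6-(TESO)octa-2,7-dienoate; 16 (2Z)-3-(tributylstannyl)but-2-enal
Product: 18 (4S,5R)-4-[(1R,3R,4Z)-1-(TBSO)-5-iodo-3-methyl-3-(TESO)pent-4-en-1-yl]-3-methylidene-5-[(1Z)-2-(tributylstannyl)prop-1-en-1-yl]oxolan-2-one, via hydroxy ester 17 (not isolated)
Conditions: CrCl2 (free of nickel salts), THF, 0 °C to rt; then PPTS (cat.), CH2Cl2, rt
Reagents that add atoms: none
Why: Divalent chromium turns the allylic bromide into an allylchromium that adds through C7 to the aldehyde in a closed chair transition state (Nozaki–Hiyama 2-(alkoxycarbonyl)allylation) with C8 cis to the CH2Cr carbon and therefore axial, which gives the syn adduct 17 and after O–C12 acyl substitution the cis lactone, while the C7 face is chosen by the C8 centre (C8–H eclipsing the alkene, the bulky C9 arm anti to the incoming aldehyde, the silyloxy group outside, equal to attack on the Re face of the enal) so that C6 and C7 are set as in the target, and without nickel the alkenyl iodide and the stannane stay untouched.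

Step 14
Reactants: 18 (4S,5R)-4-[(1R,3R,4Z)-1-(TBSO)-5-iodo-3-methyl-3-(TESO)pent-4-en-1-yl]-3-methylidene-5-[(1Z)-2-(tributylstannyl)prop-1-en-1-yl]oxolan-2-one; 19 carbon monoxide
Product: 20 (3aS,4R,6R,7Z,10Z,11aS)-4-(TBSO)-6,10-dimethyl-3-methylidene-6-(TESO)-3a,4,5,6-tetrahydrocyclodeca[b]furan-2,9(3H,11aH)-dione
Conditions: Pd2(dba)3 (10 mol %), AsPh3 (80 mol %), CO (3 atm), NMP–THF, 45 °C, 18 added by syringe pump to about 1 mM
Reagents that add atoms: none
Why: Zerovalent palladium adds oxidatively to the C2–I bond with retention, CO inserts to give the (Z)-enoylpalladium at C3, the C4 alkenyl group is transferred from tin within the same molecule and reductive elimination forms C3–C4. The closest known reaction type is the intramolecular carbonylative Stille coupling of an alkenyl halide or triflate with an alkenylstannane, which is used to make macrocyclic cross-conjugated dienones. The ten-membered carbocycle closes by reductive elimination from an eleven-membered acyl(alkenyl)palladacycle, that is by C3–C4 bond formation at the metal and not by a polar or radical cyclisation. No stereocentre is created, and both alkene geometries are carried over because oxidative addition, CO insertion and tin-to-palladium transfer all proceed with retention. The step needs CO capture before coupling and cyclisation before oligomerisation: CO-free coupling would give a strained nine-membered Z,Z-diene and the hindered 1-methylalkenylstannane transmetalates slowly, so CO insertion comes first, while the cis lactone and the two Z alkenes turn both termini toward each other and CO pressure with high dilution supports ring closure. The iodide sits at C2, far from the exo-methylene group, so a Heck closure onto C13 does not compete.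

Step 15
Reactants: 20 (3aS,4R,6R,7Z,10Z,11aS)-4-(TBSO)-6,10-dimethyl-3-methylidene-6-(TESO)-3a,4,5,6-tetrahydrocyclodeca[b]furan-2,9(3H,11aH)-dione
Product: 21 (3aR,4R,6R,7Z,10Z,11aS)-4,6-dihydroxy-6,10-dimethyl-3-methylidene-3a,4,5,6-tetrahydrocyclodeca[b]furan-2,9(3H,11aH)-dione
Conditions: HF·pyridine, pyridine, THF, 0 °C to rt
Reagents that add atoms: none
Why: Buffered hydrogen fluoride cleaves both silicon–oxygen bonds without base, so the Z,Z-dienone, the α-methylene lactone and the C6 and C7 centres are not disturbed (fluoride desilylation).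

Step 16
Reactants: 21 (3aR,4R,6R,7Z,10Z,11aS)-4,6-dihydroxy-6,10-dimethyl-3-methylidene-3a,4,5,6-tetrahydrocyclodeca[b]furan-2,9(3H,11aH)-dione; 22 tiglic acid
Product: 24 (3aR,4R,6R,7Z,10Z,11aS)-6-hydroxy-6,10-dimethyl-3-methylidene-2,9-dioxo-2,3,3a,4,5,6,9,11a-octahydrocyclodeca[b]furan-4-yl (2E)-2-methylbut-2-enoate, via mixed anhydride 23 (not isolated)
Conditions: 22, 2,4,6-Cl3C6H2COCl, Et3N, toluene, rt; then 21, DMAP, rt
Reagents that add atoms: none
Why: In this Yamaguchi esterification the acylpyridinium formed from the mixed anhydride acylates only the secondary C8 hydroxyl, the tertiary C10 hydroxyl (free or as hemiketal) being too hindered, and the E geometry of tiglic acid is carried into the ester.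

Compound list
1 | (2E)-3-methylpent-2-en-4-yn-1-ol | C#C/C(C)=C/CO | starting material
2 | [(2S,3S)-3-ethynyl-3-methyloxiran-2-yl]methanol | C#C[C@]1(C)O[C@H]1CO | intermediate
3 | (3R)-3-methylpent-4-yne-1,3-diol | C#C[C@](C)(O)CCO | intermediate
4 | (3R,4Z)-5-iodo-3-methylpent-4-ene-1,3-diol | I/C=C\[C@](C)(O)CCO | intermediate
5 | (1Z,3R)-1-iodo-3-methyl-3,5-bis[(triethylsilyl)oxy]pent-1-ene | I/C=C\[C@](C)(O[Si](CC)(CC)CC)CCO[Si](CC)(CC)CC | intermediate
6 | (3R,4Z)-5-iodo-3-methyl-3-[(triethylsilyl)oxy]pent-4-enal | I/C=C\[C@](C)(O[Si](CC)(CC)CC)CC=O | intermediate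
7 | methyl prop-2-ynoate (methyl propiolate) | C#CC(=O)OC | starting material
8 | methyl (4R,6R,7Z)-4-hydroxy-8-iodo-6-methyl-6-[(triethylsilyl)oxy]oct-7-en-2-ynoate | I/C=C\[C@](C)(O[Si](CC)(CC)CC)C[C@@H](O)C#CC(=O)OC | intermediate
9 | methyl (4R,6R,7Z)-4-[(tert-butyldimethylsilyl)oxy]-8-iodo-6-methyl-6-[(triethylsilyl)oxy]oct-7-en-2-ynoate | I/C=C\[C@](C)(O[Si](CC)(CC)CC)C[C@@H](O[Si](C)(C)C(C)(C)C)C#CC(=O)OC | intermediate
10 | methyl (2Z,4R,6R,7Z)-4-[(tert-butyldimethylsilyl)oxy]-2-(hydroxymethyl)-8-iodo-6-methyl-6-[(triethylsilyl)oxy]octa-2,7-dienoate | I/C=C\[C@](C)(O[Si](CC)(CC)CC)C[C@@H](O[Si](C)(C)C(C)(C)C)/C=C(/CO)C(=O)OC | intermediate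
11 | methyl (2E,4R,6R,7Z)-2-(bromomethyl)-4-[(tert-butyldimethylsilyl)oxy]-8-iodo-6-methyl-6-[(triethylsilyl)oxy]octa-2,7-dienoate | I/C=C\[C@](C)(O[Si](CC)(CC)CC)C[C@@H](O[Si](C)(C)C(C)(C)C)/C=C(/CBr)C(=O)OC | intermediate
12 | methyl (2Z,4R,6R,7Z)-2-(bromomethyl)-4-[(tert-butyldimethylsilyl)oxy]-8-iodo-6-methyl-6-[(triethylsilyl)oxy]octa-2,7-dienoate | I/C=C\[C@](C)(O[Si](CC)(CC)CC)C[C@@H](O[Si](C)(C)C(C)(C)C)/C=C(\CBr)C(=O)OC | intermediate
13 | ethyl but-2-ynoate | CCOC(=O)C#CC | starting material
14 | ethyl (2Z)-3-(tributylstannyl)but-2-enoate | CCCC[Sn](CCCC)(CCCC)/C(C)=C\C(=O)OCC | intermediate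
15 | (2Z)-3-(tributylstannyl)but-2-en-1-ol | CCCC[Sn](CCCC)(CCCC)/C(C)=C\CO | intermediate
16 | (2Z)-3-(tributylstannyl)but-2-enal | CCCC[Sn](CCCC)(CCCC)/C(C)=C\C=O | intermediate
17 | methyl (3S,4R,5Z)-3-[(1R,3R,4Z)-1-[(tert-butyldimethylsilyl)oxy]-5-iodo-3-methyl-3-[(triethylsilyl)oxy]pent-4-en-1-yl]-4-hydroxy-2-methylidene-6-(tributylstannyl)hept-5-enoate | C=C(C(=O)OC)[C@@H]([C@@H](O)/C=C(/C)[Sn](CCCC)(CCCC)CCCC)[C@H](O[Si](C)(C)C(C)(C)C)C[C@@](C)(O[Si](CC)(CC)CC)/C=C\I | intermediate
18 | (4S,5R)-4-[(1R,3R,4Z)-1-[(tert-butyldimethylsilyl)oxy]-5-iodo-3-methyl-3-[(triethylsilyl)oxy]pent-4-en-1-yl]-3-methylidene-5-[(1Z)-2-(tributylstannyl)prop-1-en-1-yl]oxolan-2-one | C=C1C(=O)O[C@@H](/C=C(/C)[Sn](CCCC)(CCCC)CCCC)[C@H]1[C@H](O[Si](C)(C)C(C)(C)C)C[C@@](C)(O[Si](CC)(CC)CC)/C=C\I | intermediate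
19 | carbon monoxide | [C-]#[O+] | starting material
20 | (3aS,4R,6R,7Z,10Z,11aS)-4-[(tert-butyldimethylsilyl)oxy]-6,10-dimethyl-3-methylidene-6-[(triethylsilyl)oxy]-3a,4,5,6-tetrahydrocyclodeca[b]furan-2,9(3H,11aH)-dione | C=C1C(=O)O[C@H]2/C=C(/C)C(=O)/C=C\[C@](C)(O[Si](CC)(CC)CC)C[C@@H](O[Si](C)(C)C(C)(C)C)[C@@H]12 | intermediate
21 | (3aR,4R,6R,7Z,10Z,11aS)-4,6-dihydroxy-6,10-dimethyl-3-methylidene-3a,4,5,6-tetrahydrocyclodeca[b]furan-2,9(3H,11aH)-dione | C=C1C(=O)O[C@H]2/C=C(/C)C(=O)/C=C\[C@](C)(O)C[C@@H](O)[C@@H]12 | intermediate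
22 | (2E)-2-methylbut-2-enoic acid (tiglic acid) | C/C=C(\C)C(=O)O | starting material
23 | (2E)-2-methylbut-2-enoic 2,4,6-trichlorobenzoic anhydride | C/C=C(\C)C(=O)OC(=O)c1c(Cl)cc(Cl)cc1Cl | intermediate
24 | (3aR,4R,6R,7Z,10Z,11aS)-6-hydroxy-6,10-dimethyl-3-methylidene-2,9-dioxo-2,3,3a,4,5,6,9,11a-octahydrocyclodeca[b]furan-4-yl (2E)-2-methylbut-2-enoate | C=C1C(=O)O[C@H]2/C=C(/C)C(=O)/C=C\[C@](C)(O)C[C@@H](OC(=O)/C(C)=C/C)[C@@H]12 | target

Total step count: 16 steps.
Longest linear sequence: 13 steps (steps 1–9 and 13–16, from 1 to 24); fragment 2 takes steps 10–12.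

Steps most likely to fail

1. Step 14 (carbonylative macrocyclisation). Transfer of the hindered 1-methylalkenyl group from tin to the acylpalladium may be too slow for a ten-membered closure. Oligomerisation, CO-free coupling or loss of tin by protonolysis could then take over. The fallback sets out from 18 and comes back at 20, closing the ring by a polar addition instead. Reductive carbonylation of the C2 iodide of 18 (Pd(PPh3)4, CO, slow addition of Bu3SnH, THF, 50 °C) should give the C3 (Z)-enal stannane F1. Iodine (CH2Cl2, 0 °C) would replace the C4 tin by iodine with retention to give the iodo enal F2. An intramolecular Nozaki–Hiyama–Kishi reaction (CrCl2, catalytic NiCl2, DMSO–THF, high dilution) would join C4 to the C3 aldehyde and give the macrocyclic C3 alcohol F3 as an epimer mixture. Dess–Martin periodinane (NaHCO3, CH2Cl2) would oxidise it to 20.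

2. Step 13 (chromium allylation). The aldehyde may approach C7 from the face anti to the C8 silyloxy group, not the face anti to the C9 arm. This would give a cis lactone in which C6 and C7 are both inverted relative to C8; the 1,2-induction from C8 is the least certain stereochemical point of the route. The fallback sets out from 6 and comes back at 24: it keeps whatever the intrinsic preference is and corrects C8 at the end.
   - Step 6 with the mirror-image ProPhenol ligand would give the 4S alkynol F4.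
   - The operations of steps 7, 8 and 9 would then give the silyl ether F5, the hydroxymethyl enoate F6, the E bromide F7 and the Z bromide F8.
   - Allylation with 16 as in step 13 would give the hydroxy ester F9 and the lactone F10, which has C6 and C7 as in the target and C8 inverted.
   - The operations of steps 14 and 15 would give the macrocycle F11 and the 8-epi diol F12.
   - Mitsunobu esterification of F12 with tiglic acid 22 (PPh3, diisopropyl azodicarboxylate, toluene, 0 °C) would invert C8 and give 24.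

3. Step 6 (asymmetric alkynylation). The enolisable aldehyde may self-condense or lose its β-silyloxy group under the zinc alkoxide conditions, and facial control for an unbranched aliphatic aldehyde may be incomplete. The fallback sets out from 6 and comes back at 8, setting the centre by reduction instead. Lithium methyl propiolate (7, LiN(SiMe3)2, THF, −78 °C) would add to 6 without facial control to give the epimeric carbinol mixture F13. Dess–Martin periodinane would oxidise it to the ynone F14. Reduction with (R)-Alpine-Borane (THF, rt), for which the alkynyl group acts as the small substituent, should give the 4R carbinol 8.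

Further compounds
F1 | step 14 | (4S,5R)-4-[(1R,3R,4Z)-1-[(tert-butyldimethylsilyl)oxy]-3-methyl-5-oxo-3-[(triethylsilyl)oxy]pent-4-en-1-yl]-3-methylidene-5-[(1Z)-2-(tributylstannyl)prop-1-en-1-yl]oxolan-2-one | C=C1C(=O)O[C@@H](/C=C(/C)[Sn](CCCC)(CCCC)CCCC)[C@H]1[C@H](O[Si](C)(C)C(C)(C)C)C[C@@](C)(O[Si](CC)(CC)CC)/C=C\C=O
F2 | step 14 | (4S,5R)-4-[(1R,3R,4Z)-1-[(tert-butyldimethylsilyl)oxy]-3-methyl-5-oxo-3-[(triethylsilyl)oxy]pent-4-en-1-yl]-5-[(1Z)-2-iodoprop-1-en-1-yl]-3-methylideneoxolan-2-one | C=C1C(=O)O[C@@H](/C=C(/C)I)[C@H]1[C@H](O[Si](C)(C)C(C)(C)C)C[C@@](C)(O[Si](CC)(CC)CC)/C=C\C=O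
F3 | step 14 | 20 with CH(OH) in place of the C3 carbonyl (9-hydroxy in the cyclodeca[b]furan numbering), both C3 epimers | C=C1C(=O)O[C@H]2/C=C(/C)C(O)/C=C\[C@](C)(O[Si](CC)(CC)CC)C[C@@H](O[Si](C)(C)C(C)(C)C)[C@@H]12
F4 | step 13 | methyl (4S,6R,7Z)-4-hydroxy-8-iodo-6-methyl-6-[(triethylsilyl)oxy]oct-7-en-2-ynoate | I/C=C\[C@](C)(O[Si](CC)(CC)CC)C[C@H](O)C#CC(=O)OC
F5 | step 13 | methyl (4S,6R,7Z)-4-[(tert-butyldimethylsilyl)oxy]-8-iodo-6-methyl-6-[(triethylsilyl)oxy]oct-7-en-2-ynoate | I/C=C\[C@](C)(O[Si](CC)(CC)CC)C[C@H](O[Si](C)(C)C(C)(C)C)C#CC(=O)OC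
F6 | step 13 | methyl (2Z,4S,6R,7Z)-4-[(tert-butyldimethylsilyl)oxy]-2-(hydroxymethyl)-8-iodo-6-methyl-6-[(triethylsilyl)oxy]octa-2,7-dienoate | I/C=C\[C@](C)(O[Si](CC)(CC)CC)C[C@H](O[Si](C)(C)C(C)(C)C)/C=C(/CO)C(=O)OC
F7 | step 13 | methyl (2E,4S,6R,7Z)-2-(bromomethyl)-4-[(tert-butyldimethylsilyl)oxy]-8-iodo-6-methyl-6-[(triethylsilyl)oxy]octa-2,7-dienoate | I/C=C\[C@](C)(O[Si](CC)(CC)CC)C[C@H](O[Si](C)(C)C(C)(C)C)/C=C(/CBr)C(=O)OC
F8 | step 13 | methyl (2Z,4S,6R,7Z)-2-(bromomethyl)-4-[(tert-butyldimethylsilyl)oxy]-8-iodo-6-methyl-6-[(triethylsilyl)oxy]octa-2,7-dienoate | I/C=C\[C@](C)(O[Si](CC)(CC)CC)C[C@H](O[Si](C)(C)C(C)(C)C)/C=C(\CBr)C(=O)OC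
F9 | step 13 | methyl (3S,4R,5Z)-3-[(1S,3R,4Z)-1-[(tert-butyldimethylsilyl)oxy]-5-iodo-3-methyl-3-[(triethylsilyl)oxy]pent-4-en-1-yl]-4-hydroxy-2-methylidene-6-(tributylstannyl)hept-5-enoate | C=C(C(=O)OC)[C@@H]([C@@H](O)/C=C(/C)[Sn](CCCC)(CCCC)CCCC)[C@@H](O[Si](C)(C)C(C)(C)C)C[C@@](C)(O[Si](CC)(CC)CC)/C=C\I
F10 | step 13 | (4S,5R)-4-[(1S,3R,4Z)-1-[(tert-butyldimethylsilyl)oxy]-5-iodo-3-methyl-3-[(triethylsilyl)oxy]pent-4-en-1-yl]-3-methylidene-5-[(1Z)-2-(tributylstannyl)prop-1-en-1-yl]oxolan-2-one | C=C1C(=O)O[C@@H](/C=C(/C)[Sn](CCCC)(CCCC)CCCC)[C@H]1[C@@H](O[Si](C)(C)C(C)(C)C)C[C@@](C)(O[Si](CC)(CC)CC)/C=C\I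
F11 | step 13 | (3aS,4S,6R,7Z,10Z,11aS)-4-[(tert-butyldimethylsilyl)oxy]-6,10-dimethyl-3-methylidene-6-[(triethylsilyl)oxy]-3a,4,5,6-tetrahydrocyclodeca[b]furan-2,9(3H,11aH)-dione | C=C1C(=O)O[C@H]2/C=C(/C)C(=O)/C=C\[C@](C)(O[Si](CC)(CC)CC)C[C@H](O[Si](C)(C)C(C)(C)C)[C@@H]12
F12 | step 13 | (3aR,4S,6R,7Z,10Z,11aS)-4,6-dihydroxy-6,10-dimethyl-3-methylidene-3a,4,5,6-tetrahydrocyclodeca[b]furan-2,9(3H,11aH)-dione | C=C1C(=O)O[C@H]2/C=C(/C)C(=O)/C=C\[C@](C)(O)C[C@H](O)[C@@H]12
F13 | step 6 | methyl (6R,7Z)-4-hydroxy-8-iodo-6-methyl-6-[(triethylsilyl)oxy]oct-7-en-2-ynoate, mixture of C4 epimers | I/C=C\[C@](C)(O[Si](CC)(CC)CC)CC(O)C#CC(=O)OC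
F14 | step 6 | methyl (6R,7Z)-8-iodo-6-methyl-4-oxo-6-[(triethylsilyl)oxy]oct-7-en-2-ynoate | I/C=C\[C@](C)(O[Si](CC)(CC)CC)CC(=O)C#CC(=O)OC
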